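**Retrosynthetic overview** (side chain numbered C1' at the benzylic CH2 to C15' at the carbinol carbon)
1. C5'–C6': Nozaki–Hiyama–Kishi coupling of an (E)-alkenyl iodide (C6'–C15', already carrying the C12' ketone, the C11' methyl centre and the free tertiary alcohol) with a β,γ-unsaturated aryl pentenal (C1'–C5'), then oxidation to the skipped dienone and release of the phenol last.
2. Alkenyl iodide: Zr-catalysed carboalumination/iodination of a terminal alkyne (C6'=C7'), Weinreb ketone synthesis for C12'–C13', Cu-catalysed tosylate–Grignard coupling for C9'–C10'.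
3. The only stereocentre (C11') comes from (R)-Roche ester, made by ene-reductase reduction of methyl 2-(hydroxymethyl)acrylate.
4. Aldehyde: arylcopper allylation (C1'–aryl) with an (E)-allylic bromide obtained by carboalumination/formaldehyde trapping of a butynyl silyl ether (C2'=C3').
5. No ring is formed; the benzene ring is bought in as 4-hydroxy-3-methylbenzaldehyde and adjusted by bromination, O-methylation and Baeyer–Villiger oxidation.

Assumption: all five starting materials are taken as commercial, and an Old Yellow Enzyme-type ene-reductase with the reported (R)-selectivity for the hydroxymethyl acrylate is used.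

**Step 1**
Reactants: 1 methyl 2-(hydroxymethyl)acrylate
Product: 2 methyl (R)-3-hydroxy-2-methylpropanoate
Conditions: ene-reductase (flavin-dependent, Old Yellow Enzyme family, e.g. OYE3), NAD+ (cat.), formate dehydrogenase, HCO2Na, Tris–HCl buffer pH 7.5, 30 °C
Reagents that add atoms: none
Why: Asymmetric ene-reductase C=C bioreduction, in which the reduced flavin delivers hydride to the CH2 terminus and the active-site tyrosine protonates Cα from one face only, sets the (R)-methyl stereocentre (this enzyme class is reported to give the (R)-Roche ester in >99% ee).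

**Step 2**
Reactants: 2 methyl (R)-3-hydroxy-2-methylpropanoate
Product: 3 methyl (R)-2-methyl-3-(tosyloxy)propanoate
Conditions: TsCl, pyridine, CH2Cl2, 0 °C to rt
Reagents that add atoms: 4-methylbenzenesulfonyl chloride (TsCl), Cc1ccc(cc1)S(=O)(=O)Cl
Why: Sulfonylation of the primary alcohol with a weak base at low temperature leaves the α-stereocentre untouched and avoids β-elimination.

**Step 3**
Reactants: 3 methyl (R)-2-methyl-3-(tosyloxy)propanoate
Product: 4 (S)-3-hydroxy-2-methylpropyl 4-methylbenzenesulfonate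
Conditions: i-Bu2AlH (2.5 equiv), CH2Cl2, −78 to −20 °C; aq. potassium sodium tartrate
Reagents that add atoms: none
Why: Chemoselective hydride reduction of the ester to the primary alcohol, since alkyl tosylates are inert to i-Bu2AlH at low temperature and no base is present to epimerise the centre.

**Step 4**
Reactants: 4 (S)-3-hydroxy-2-methylpropyl 4-methylbenzenesulfonate
Product: 5 (S)-3-((tert-butyldimethylsilyl)oxy)-2-methylpropyl 4-methylbenzenesulfonate
Conditions: TBSCl, imidazole, CH2Cl2, 0 °C to rt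
Reagents that add atoms: tert-butyldimethylsilyl chloride (TBSCl), CC(C)(C)[Si](C)(C)Cl
Why: Corey silylation of the primary alcohol masks the future C12' oxygen under near-neutral conditions that do not trigger oxetane formation.

**Step 5**
Reactants: 5 (S)-3-((tert-butyldimethylsilyl)oxy)-2-methylpropyl 4-methylbenzenesulfonate; 6 (4-bromobut-1-yn-1-yl)trimethylsilane
Product: 8 (R)-tert-butyldimethyl((2-methyl-7-(trimethylsilyl)hept-6-yn-1-yl)oxy)silane, via Grignard reagent 7 (not isolated)
Conditions: 6 (2 equiv), Mg, THF, rt; then 5, Li2CuCl4 (5 mol%), THF, −78 °C to rt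
Reagents that add atoms: none
Why: Kochi-type Cu-catalysed sp3–sp3 cross-coupling of a primary tosylate with a Grignard reagent forms C9'–C10' at the CH2 next to the stereocentre, which is not involved.

**Step 6**
Reactants: 8 (R)-tert-butyldimethyl((2-methyl-7-(trimethylsilyl)hept-6-yn-1-yl)oxy)silane
Product: 9 (R)-tert-butyldimethyl((2-methylhept-6-yn-1-yl)oxy)silane
Conditions: K2CO3 (0.3 equiv), MeOH, rt
Reagents that add atoms: none
Why: Base-catalysed protodesilylation (methanolysis) of the alkynyl C–Si bond leaves the alkyl TBS ether intact.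

**Step 7**
Reactants: 9 (R)-tert-butyldimethyl((2-methylhept-6-yn-1-yl)oxy)silane
Product: 11 (R,E)-tert-butyl((7-iodo-2,6-dimethylhept-6-en-1-yl)oxy)dimethylsilane, via alkenylalane 10 (not isolated)
Conditions: AlMe3 (2.5 equiv), Cp2ZrCl2 (0.25 equiv), CH2Cl2, 0 °C to rt; then I2, THF, −30 to 0 °C
Reagents that add atoms: trimethylaluminium (AlMe3), C[Al](C)C; iodine, II
Why: Negishi Zr-catalysed carboalumination adds Me–Al syn across the terminal alkyne with methyl on the internal carbon, and iodinolysis with retention gives the (E)-2-methylalkenyl iodide.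

**Step 8**
Reactants: 11 (R,E)-tert-butyl((7-iodo-2,6-dimethylhept-6-en-1-yl)oxy)dimethylsilane
Product: 12 (R,E)-7-iodo-2,6-dimethylhept-6-en-1-ol
Conditions: TsOH·H2O (10 mol%), MeOH, rt
Reagents that add atoms: none
Why: Acid-catalysed methanolysis of the primary TBS ether, to which the alkenyl iodide is stable.

**Step 9**
Reactants: 12 (R,E)-7-iodo-2,6-dimethylhept-6-en-1-ol
Product: 13 (R,E)-7-iodo-2,6-dimethylhept-6-enoic acid
Conditions: TEMPO (20 mol%), PhI(OAc)2 (2.2 equiv), MeCN/H2O 1:1, rt
Reagents that add atoms: water, O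
Why: TEMPO/PhI(OAc)2 (Epp–Widlanski) oxidation takes the primary alcohol to the acid under mildly acidic conditions that do not epimerise the α-methyl centre.

**Step 10**
Reactants: 13 (R,E)-7-iodo-2,6-dimethylhept-6-enoic acid
Product: 14 (R,E)-7-iodo-N-methoxy-N,2,6-trimethylhept-6-enamide
Conditions: MeNHOMe·HCl, EDC·HCl, HOBt, i-Pr2NEt, CH2Cl2, 0 °C to rt
Reagents that add atoms: N,O-dimethylhydroxylamine hydrochloride, CNOC.Cl
Why: Carbodiimide amide coupling gives the Weinreb amide, and a simple α-alkyl acid couples without racemisation.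

**Step 11**
Reactants: 15 4-bromo-2-methylbutan-2-ol
Product: 16 ((4-bromo-2-methylbutan-2-yl)oxy)trimethylsilane
Conditions: TMSCl, imidazole, CH2Cl2, 0 °C to rt
Reagents that add atoms: chlorotrimethylsilane (TMSCl), C[Si](C)(C)Cl
Why: Silylation of the tertiary alcohol allows a Grignard reagent to be formed from the bromide.

**Step 12**
Reactants: 14 (R,E)-7-iodo-N-methoxy-N,2,6-trimethylhept-6-enamide; 16 ((4-bromo-2-methylbutan-2-yl)oxy)trimethylsilane
Product: 19 (6R,10E)-2-hydroxy-11-iodo-2,6,10-trimethylundec-10-en-5-one, via Grignard reagent 17 (not isolated), via silyl ether ketone 18 (not isolated)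
Conditions: 16 (2.5 equiv), Mg, THF, 40 °C; then 14, THF, 0 °C; then 1 M HCl, THF, rt, 30 min
Reagents that add atoms: none
Why: Weinreb ketone synthesis, in which the chelated tetrahedral adduct stops at the ketone without over-addition or α-epimerisation, and the dilute-acid work-up cleaves the labile tertiary TMS ether.

**Step 13**
Reactants: 20 4-hydroxy-3-methylbenzaldehyde
Product: 21 3-bromo-4-hydroxy-5-methylbenzaldehyde
Conditions: Br2, AcOH, rt
Reagents that add atoms: bromine, BrBr
Why: Electrophilic aromatic bromination is directed by the phenol OH to its only free ortho position, the para position being blocked.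

**Step 14**
Reactants: 21 3-bromo-4-hydroxy-5-methylbenzaldehyde
Product: 22 3-bromo-4-methoxy-5-methylbenzaldehyde
Conditions: MeI, K2CO3, DMF, rt
Reagents that add atoms: iodomethane, CI
Why: Williamson O-methylation of the phenol.

**Step 15**
Reactants: 22 3-bromo-4-methoxy-5-methylbenzaldehyde
Product: 24 3-bromo-4-methoxy-5-methylphenol, via aryl formate 23 (not isolated)
Conditions: mCPBA, CH2Cl2, rt; then K2CO3 (cat.), MeOH, rt
Reagents that add atoms: 3-chloroperoxybenzoic acid (mCPBA), OOC(=O)c1cccc(Cl)c1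
Why: Baeyer–Villiger (Dakin-type) oxidation, in which the electron-rich aryl group migrates in preference to H, gives the formate, which is methanolysed to the phenol.

**Step 16**
Reactants: 24 3-bromo-4-methoxy-5-methylphenol
Product: 25 (3-bromo-4-methoxy-5-methylphenoxy)triisopropylsilane
Conditions: TIPSCl, imidazole, DMF, rt
Reagents that add atoms: chlorotriisopropylsilane (TIPSCl), CC(C)[Si](Cl)(C(C)C)C(C)C
Why: Silylation of the phenol with a bulky group that withstands organolithium and acid and is removed later with fluoride.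

**Step 17**
Reactants: 26 tert-butyl(but-3-yn-1-yloxy)dimethylsilane
Product: 28 (E)-5-((tert-butyldimethylsilyl)oxy)-3-methylpent-2-en-1-ol, via alkenylalane 27 (not isolated)
Conditions: AlMe3 (2.5 equiv), Cp2ZrCl2 (0.25 equiv), CH2Cl2, rt; then n-BuLi, THF, −78 °C; (CH2O)n, −78 °C to rt
Reagents that add atoms: trimethylaluminium (AlMe3), C[Al](C)C; paraformaldehyde (as formaldehyde), C=O
Why: Negishi carboalumination (syn Me–Al addition) followed by formaldehyde trapping of the alkenylalanate with retention gives the (E)-trisubstituted allylic alcohol.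

**Step 18**
Reactants: 28 (E)-5-((tert-butyldimethylsilyl)oxy)-3-methylpent-2-en-1-ol
Product: 29 (E)-((5-bromo-3-methylpent-3-en-1-yl)oxy)(tert-butyl)dimethylsilane
Conditions: CBr4, PPh3, CH2Cl2, 0 °C
Reagents that add atoms: tetrabromomethane, BrC(Br)(Br)Br
Why: Appel bromination of the primary allylic alcohol proceeds under neutral conditions without allylic transposition or E/Z scrambling.

**Step 19**
Reactants: 25 (3-bromo-4-methoxy-5-methylphenoxy)triisopropylsilane; 29 (E)-((5-bromo-3-methylpent-3-en-1-yl)oxy)(tert-butyl)dimethylsilane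
Product: 32 (E)-tert-butyl((5-(2-methoxy-3-methyl-5-((triisopropylsilyl)oxy)phenyl)-3-methylpent-3-en-1-yl)oxy)dimethylsilane, via aryllithium 30 (not isolated), via arylcopper 31 (not isolated)
Conditions: n-BuLi, THF, −78 °C; CuBr·SMe2 (1 equiv), −78 to −40 °C; then 29, −78 °C to rt
Reagents that add atoms: none
Why: Bromine–lithium exchange, transmetallation to copper and SN2 allylation at the unhindered CH2 terminus of the γ,γ-disubstituted allylic bromide form the aryl–C1' bond with retention of the (E)-alkene.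

**Step 20**
Reactants: 32 (E)-tert-butyl((5-(2-methoxy-3-methyl-5-((triisopropylsilyl)oxy)phenyl)-3-methylpent-3-en-1-yl)oxy)dimethylsilane
Product: 33 (E)-5-(2-methoxy-3-methyl-5-((triisopropylsilyl)oxy)phenyl)-3-methylpent-3-en-1-ol
Conditions: PPTS (20 mol%), MeOH, rt
Reagents that add atoms: none
Why: Mild acid-catalysed methanolysis cleaves the primary alkyl TBS ether selectively because aryl TIPS ethers are stable to acid.

**Step 21**
Reactants: 33 (E)-5-(2-methoxy-3-methyl-5-((triisopropylsilyl)oxy)phenyl)-3-methylpent-3-en-1-ol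
Product: 34 (E)-5-(2-methoxy-3-methyl-5-((triisopropylsilyl)oxy)phenyl)-3-methylpent-3-enal
Conditions: Dess–Martin periodinane, NaHCO3, CH2Cl2, 0 °C; used crude at once
Reagents that add atoms: none
Why: Dess–Martin oxidation under buffered, non-basic conditions gives the β,γ-unsaturated aldehyde without moving the double bond into conjugation.

**Step 22**
Reactants: 19 (6R,10E)-2-hydroxy-11-iodo-2,6,10-trimethylundec-10-en-5-one; 34 (E)-5-(2-methoxy-3-methyl-5-((triisopropylsilyl)oxy)phenyl)-3-methylpent-3-enal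
Product: 36 (6R,10E,14E)-2,12-dihydroxy-16-(2-methoxy-3-methyl-5-((triisopropylsilyl)oxy)phenyl)-2,6,10,14-tetramethylhexadeca-10,14-dien-5-one (mixture of C12 epimers), via alkenylchromium dichloride 35 (not isolated)
Conditions: CrCl2 (6 equiv), NiCl2 (2 mol%), degassed DMF, rt
Reagents that add atoms: none
Why: Nozaki–Hiyama–Kishi coupling (oxidative addition to zerovalent nickel, transmetallation to trivalent chromium with retention of the (E)-geometry) adds selectively to the aldehyde under non-basic conditions that tolerate the ketone and free tertiary alcohol; the new carbinol centre is a mixture that the next oxidation erases.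

**Step 23**
Reactants: 36 (6R,10E,14E)-2,12-dihydroxy-16-(2-methoxy-3-methyl-5-((triisopropylsilyl)oxy)phenyl)-2,6,10,14-tetramethylhexadeca-10,14-dien-5-one
Product: 37 (6R,10E,14E)-2-hydroxy-16-(2-methoxy-3-methyl-5-((triisopropylsilyl)oxy)phenyl)-2,6,10,14-tetramethylhexadeca-10,14-diene-5,12-dione
Conditions: Dess–Martin periodinane, NaHCO3, CH2Cl2, 0 °C
Reagents that add atoms: none
Why: Dess–Martin oxidation of the secondary allylic alcohol under buffered conditions neither isomerises the skipped dienone nor epimerises the α-methyl ketone, and the tertiary alcohol is inert.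

**Step 24**
Reactants: 37 (6R,10E,14E)-2-hydroxy-16-(2-methoxy-3-methyl-5-((triisopropylsilyl)oxy)phenyl)-2,6,10,14-tetramethylhexadeca-10,14-diene-5,12-dione
Product: 38 (6R,10E,14E)-2-hydroxy-16-(5-hydroxy-2-methoxy-3-methylphenyl)-2,6,10,14-tetramethylhexadeca-10,14-diene-5,12-dione (CNP0209286.1)
Conditions: TBAF, AcOH (1:1), THF, 0 °C
Reagents that add atoms: none
Why: Fluoride-mediated desilylation of the aryl silyl ether, buffered with AcOH so that the skipped enone and the α-methyl ketone never see free base.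

**Compound list**
1 | methyl 2-(hydroxymethyl)acrylate | C=C(CO)C(=O)OC | starting material
2 | methyl (R)-3-hydroxy-2-methylpropanoate | OC[C@@H](C)C(=O)OC | intermediate
3 | methyl (R)-2-methyl-3-(tosyloxy)propanoate | Cc1ccc(cc1)S(=O)(=O)OC[C@@H](C)C(=O)OC | intermediate
4 | (S)-3-hydroxy-2-methylpropyl 4-methylbenzenesulfonate | Cc1ccc(cc1)S(=O)(=O)OC[C@@H](C)CO | intermediate
5 | (S)-3-((tert-butyldimethylsilyl)oxy)-2-methylpropyl 4-methylbenzenesulfonate | Cc1ccc(cc1)S(=O)(=O)OC[C@@H](C)CO[Si](C)(C)C(C)(C)C | intermediate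
6 | (4-bromobut-1-yn-1-yl)trimethylsilane | C[Si](C)(C)C#CCCBr | starting material
7 | (4-(trimethylsilyl)but-3-yn-1-yl)magnesium bromide | C[Si](C)(C)C#CCC[Mg]Br | intermediate
8 | (R)-tert-butyldimethyl((2-methyl-7-(trimethylsilyl)hept-6-yn-1-yl)oxy)silane | C[Si](C)(C)C#CCCC[C@@H](C)CO[Si](C)(C)C(C)(C)C | intermediate
9 | (R)-tert-butyldimethyl((2-methylhept-6-yn-1-yl)oxy)silane | C#CCCC[C@@H](C)CO[Si](C)(C)C(C)(C)C | intermediate
10 | [(1E,6R)-7-((tert-butyldimethylsilyl)oxy)-2,6-dimethylhept-1-en-1-yl]dimethylalane | C[Al](C)/C=C(\C)CCC[C@@H](C)CO[Si](C)(C)C(C)(C)C | intermediate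
11 | (R,E)-tert-butyl((7-iodo-2,6-dimethylhept-6-en-1-yl)oxy)dimethylsilane | I/C=C(\C)CCC[C@@H](C)CO[Si](C)(C)C(C)(C)C | intermediate
12 | (R,E)-7-iodo-2,6-dimethylhept-6-en-1-ol | I/C=C(\C)CCC[C@@H](C)CO | intermediate
13 | (R,E)-7-iodo-2,6-dimethylhept-6-enoic acid | I/C=C(\C)CCC[C@@H](C)C(=O)O | intermediate
14 | (R,E)-7-iodo-N-methoxy-N,2,6-trimethylhept-6-enamide | I/C=C(\C)CCC[C@@H](C)C(=O)N(C)OC | intermediate
15 | 4-bromo-2-methylbutan-2-ol | CC(C)(O)CCBr | starting material
16 | ((4-bromo-2-methylbutan-2-yl)oxy)trimethylsilane | C[Si](C)(C)OC(C)(C)CCBr | intermediate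
17 | (3-methyl-3-((trimethylsilyl)oxy)butyl)magnesium bromide | C[Si](C)(C)OC(C)(C)CC[Mg]Br | intermediate
18 | (6R,10E)-11-iodo-2,6,10-trimethyl-2-((trimethylsilyl)oxy)undec-10-en-5-one | I/C=C(\C)CCC[C@@H](C)C(=O)CCC(C)(C)O[Si](C)(C)C | intermediate
19 | (6R,10E)-2-hydroxy-11-iodo-2,6,10-trimethylundec-10-en-5-one | I/C=C(\C)CCC[C@@H](C)C(=O)CCC(C)(C)O | intermediate
20 | 4-hydroxy-3-methylbenzaldehyde | Cc1cc(C=O)ccc1O | starting material
21 | 3-bromo-4-hydroxy-5-methylbenzaldehyde | Cc1cc(C=O)cc(Br)c1O | intermediate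
22 | 3-bromo-4-methoxy-5-methylbenzaldehyde | COc1c(C)cc(C=O)cc1Br | intermediate
23 | 3-bromo-4-methoxy-5-methylphenyl formate | COc1c(C)cc(OC=O)cc1Br | intermediate
24 | 3-bromo-4-methoxy-5-methylphenol | COc1c(C)cc(O)cc1Br | intermediate
25 | (3-bromo-4-methoxy-5-methylphenoxy)triisopropylsilane | COc1c(C)cc(O[Si](C(C)C)(C(C)C)C(C)C)cc1Br | intermediate
26 | tert-butyl(but-3-yn-1-yloxy)dimethylsilane | C#CCCO[Si](C)(C)C(C)(C)C | starting material
27 | (E)-(4-((tert-butyldimethylsilyl)oxy)-2-methylbut-1-en-1-yl)dimethylalane | C[Al](C)/C=C(\C)CCO[Si](C)(C)C(C)(C)C | intermediate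
28 | (E)-5-((tert-butyldimethylsilyl)oxy)-3-methylpent-2-en-1-ol | OC/C=C(\C)CCO[Si](C)(C)C(C)(C)C | intermediate
29 | (E)-((5-bromo-3-methylpent-3-en-1-yl)oxy)(tert-butyl)dimethylsilane | BrC/C=C(\C)CCO[Si](C)(C)C(C)(C)C | intermediate
30 | (2-methoxy-3-methyl-5-((triisopropylsilyl)oxy)phenyl)lithium | COc1c(C)cc(O[Si](C(C)C)(C(C)C)C(C)C)cc1[Li] | intermediate
31 | (2-methoxy-3-methyl-5-((triisopropylsilyl)oxy)phenyl)copper | COc1c(C)cc(O[Si](C(C)C)(C(C)C)C(C)C)cc1[Cu] | intermediate
32 | (E)-tert-butyl((5-(2-methoxy-3-methyl-5-((triisopropylsilyl)oxy)phenyl)-3-methylpent-3-en-1-yl)oxy)dimethylsilane | COc1c(C)cc(O[Si](C(C)C)(C(C)C)C(C)C)cc1C/C=C(\C)CCO[Si](C)(C)C(C)(C)C | intermediate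
33 | (E)-5-(2-methoxy-3-methyl-5-((triisopropylsilyl)oxy)phenyl)-3-methylpent-3-en-1-ol | COc1c(C)cc(O[Si](C(C)C)(C(C)C)C(C)C)cc1C/C=C(\C)CCO | intermediate
34 | (E)-5-(2-methoxy-3-methyl-5-((triisopropylsilyl)oxy)phenyl)-3-methylpent-3-enal | COc1c(C)cc(O[Si](C(C)C)(C(C)C)C(C)C)cc1C/C=C(\C)CC=O | intermediate
35 | dichloro[(1E,6R)-10-hydroxy-2,6,10-trimethyl-7-oxoundec-1-en-1-yl]chromium | Cl[Cr](Cl)/C=C(\C)CCC[C@@H](C)C(=O)CCC(C)(C)O | intermediate
36 | (6R,10E,14E)-2,12-dihydroxy-16-(2-methoxy-3-methyl-5-((triisopropylsilyl)oxy)phenyl)-2,6,10,14-tetramethylhexadeca-10,14-dien-5-one (C12 epimers) | COc1c(C)cc(O[Si](C(C)C)(C(C)C)C(C)C)cc1C/C=C(\C)CC(O)/C=C(\C)CCC[C@@H](C)C(=O)CCC(C)(C)O | intermediate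
37 | (6R,10E,14E)-2-hydroxy-16-(2-methoxy-3-methyl-5-((triisopropylsilyl)oxy)phenyl)-2,6,10,14-tetramethylhexadeca-10,14-diene-5,12-dione | COc1c(C)cc(O[Si](C(C)C)(C(C)C)C(C)C)cc1C/C=C(\C)CC(=O)/C=C(\C)CCC[C@@H](C)C(=O)CCC(C)(C)O | intermediate
38 | (6R,10E,14E)-2-hydroxy-16-(5-hydroxy-2-methoxy-3-methylphenyl)-2,6,10,14-tetramethylhexadeca-10,14-diene-5,12-dione | COc1c(C)cc(O)cc1C/C=C(\C)CC(=O)/C=C(\C)CCC[C@@H](C)C(=O)CCC(C)(C)O | target

**Totals**
Total step count: 24.
Longest linear sequence: 14 steps (steps 1–10, 12, 22, 23, 24).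

**Three steps most likely to fail, each with a fallback**

Step 22 (with the aldehyde made in step 21): the β,γ-unsaturated aldehyde 34 can slip into conjugation, and trisubstituted alkenyl iodides can be sluggish in the chromium-mediated coupling. The fallback replaces carbonyl addition plus oxidation by an acyl cross-coupling that forms the C5' ketone directly under neutral conditions. It sets out from 33 and 19 and comes back at 37, bypassing steps 21–23. Alcohol 33 is oxidised (TEMPO, PhI(OAc)2, MeCN/H2O) to the pentenoic acid F1, which is condensed with thiophenol (EDC·HCl, DMAP cat., CH2Cl2) to the S-phenyl thioester F2. Iodide 19 is stannylated (Me3SnSnMe3, Pd(PPh3)4, toluene, 80 °C) to the (E)-alkenylstannane F3. Liebeskind–Srogl coupling of F2 with F3 (Pd2(dba)3, tri(2-furyl)phosphine, CuO2PPh2, THF, rt) gives 37.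

Step 5: the Cu-catalysed coupling at a β-branched tosylate with a functionalised homopropargyl Grignard reagent may be slow or give Wurtz and elimination products. The fallback builds the alkyne by allylation and one-carbon homologation instead of bringing it in preformed. It sets out from 5 and comes back at 9. Tosylate 5 is coupled with the far more reactive allylmagnesium bromide (Li2CuCl4 cat., THF) to the terminal alkene F4. Hydroboration–oxidation (9-BBN, THF; then H2O2, NaOH) gives the primary alcohol F5, and Dess–Martin oxidation gives the aldehyde F6. Ohira–Bestmann homologation (dimethyl (1-diazo-2-oxopropyl)phosphonate, K2CO3, MeOH) then delivers alkyne 9.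

Step 19: the arylcopper allylation can suffer from SN2' attack, homocoupling or butylation by the bromobutane formed in the exchange. The fallback changes from organocopper substitution to a palladium π-allyl cross-coupling. It sets out from 25 and comes back at 32. Bromide 25 is lithiated (n-BuLi, THF, −78 °C) and quenched with 2-isopropoxy-4,4,5,5-tetramethyl-1,3,2-dioxaborolane to the aryl pinacol boronate F7. Suzuki–Miyaura allyl–aryl coupling of F7 with bromide 29 (Pd(PPh3)4, K2CO3, THF/H2O, 60 °C) attacks the less hindered allyl terminus and gives 32.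

**Further compounds**
F1 | step 22 | (E)-5-(2-methoxy-3-methyl-5-((triisopropylsilyl)oxy)phenyl)-3-methylpent-3-enoic acid | COc1c(C)cc(O[Si](C(C)C)(C(C)C)C(C)C)cc1C/C=C(\C)CC(=O)O
F2 | step 22 | S-phenyl (E)-5-(2-methoxy-3-methyl-5-((triisopropylsilyl)oxy)phenyl)-3-methylpent-3-enethioate | COc1c(C)cc(O[Si](C(C)C)(C(C)C)C(C)C)cc1C/C=C(\C)CC(=O)Sc1ccccc1
F3 | step 22 | (6R,10E)-2-hydroxy-2,6,10-trimethyl-11-(trimethylstannyl)undec-10-en-5-one | C[Sn](C)(C)/C=C(\C)CCC[C@@H](C)C(=O)CCC(C)(C)O
F4 | step 5 | (R)-tert-butyldimethyl((2-methylhex-5-en-1-yl)oxy)silane | C=CCC[C@@H](C)CO[Si](C)(C)C(C)(C)C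
F5 | step 5 | (R)-6-((tert-butyldimethylsilyl)oxy)-5-methylhexan-1-ol | OCCCC[C@@H](C)CO[Si](C)(C)C(C)(C)C
F6 | step 5 | (R)-6-((tert-butyldimethylsilyl)oxy)-5-methylhexanal | O=CCCC[C@@H](C)CO[Si](C)(C)C(C)(C)C
F7 | step 19 | triisopropyl(4-methoxy-3-methyl-5-(4,4,5,5-tetramethyl-1,3,2-dioxaborolan-2-yl)phenoxy)silane | COc1c(C)cc(O[Si](C(C)C)(C(C)C)C(C)C)cc1B1OC(C)(C)C(C)(C)O1
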